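(All runs are simulated for an exercise, and the scatter is random.)

Reagent left over once every substrate has had its partner is what I count first. By the steps under discussion, one target costs one reagent and one self-condensation product costs two. Reagent charge minus substrate charge is 0.00650 M, my spare reagent, and it pays for 0.00325 M of self-condensation product. Each further mole of product takes two moles off the target.

in all of them: substrate 0.013 M (in portions, 2); reagent 0.0195 M
- ash: free catalyst 0.85 mM; temperature −5 °C; run made earlier; portions every 3.0 min
- birch: free catalyst 2 mM; temperature 12 °C; run made earlier; portions every 3.0 min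
- Saturday's: free catalyst 1.3 mM; at 0 °C until 12 min, from then on at 25 °C; the portions of substrate follow each other after 3.0 min, the first at the start; time 25 min
- Tuesday's: free catalyst 0.60 mM; at 25 °C throughout; the portions of substrate follow each other after 3.0 min, the first at the start; time 40 min

| run | time / min | target / % | substrate / % |
|---|---|---|---|
| ash | 1.33 | 0.6 | 47.8 |
| ash | 4.00 | 1.0 | 95.2 |
| ash | 8.00 | 2.0 | 93.6 |
| ash | 10.0 | 3.4 | 92.7 |
| ash | 15.0 | 4.9 | 90.7 |
| ash | 20.0 | 8.3 | 85.4 |
| ash | 25.0 | 10.1 | 86.6 |
| birch | 2.00 | 9.2 | 34.8 |
| birch | 4.00 | 19.0 | 71.2 |
| birch | 6.00 | 30.7 | 56.6 |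
| birch | 8.00 | 43.3 | 49.6 |
| birch | 12.0 | 58.5 | 32.5 |
| birch | 15.0 | 66.7 | 22.0 |

(standard deviation of a reading: 1 percentage point)

- steps under discussion: catalyst intermediate C -> free catalyst + target; 2 reagent -> self-condensation product; substrate + free catalyst <-> catalyst intermediate A; catalyst intermediate A -> catalyst intermediate B; reagent + catalyst intermediate B <-> catalyst intermediate C

* the flask that ends with the higher amount of target, in percent of the substrate charged, or "neither" when 2 percentage points or less lies between them (Saturday's / Tuesday's / neither)
* final target, as a percentage of the substrate charged, in Saturday's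
* final target, as a percentage of the substrate charged, in Tuesday's

Two extreme flasks can be done in the head. With a catalyst so quick that self-condensation gets nowhere, target reaches 100%, substrate is the limiting reagent and the spare stays in the flask. With a catalyst so slow that self-condensation eats the reagent first, no target forms. The real flasks lie between, and the readings give target and substrate but not reagent, so I can only rank them.

Warmth buys pace: the ash run at −5 °C reaches 10.1% by 25.0 min, while the birch run at 12 °C climbs from 19.0% to 43.3% between 4.00 min and 8.00 min. Saturday's flask sits at 0 °C until 12 min, close to ash, so I expect target to come slowly there; what self-condensation takes from the reagent in those minutes the readings do not show. At 25 °C it then holds 2.17 times the catalyst of Tuesday's flask. If pace follows catalyst, it needs half of Tuesday's hot time for the same target, and self-condensation, which uses no catalyst, gets that much less time at 25 °C. I commit to Saturday's ahead, without a figure for either flask.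

The forecast says Saturday's, with 84% for Saturday's and 72% for Tuesday's: “Reagent may run out, so I expect Saturday's to be higher”.

Saturday's ends at 75.0% and Tuesday's at 64.5%, so Saturday's is ahead as the forecast said, though each figure is lower than the forecast's.

    catalyst intermediate C → free catalyst + target (k = 0.350 min⁻¹, Ea = 82.0 kJ mol⁻¹)
    2 reagent → self-condensation product (k = 1.40 M⁻¹ min⁻¹, Ea = 41.0 kJ mol⁻¹)
    substrate + free catalyst ⇌ catalyst intermediate A (K = 29.0 M⁻¹, k = 160 M⁻¹ min⁻¹, Ea = 53.0 kJ mol⁻¹, ΔH = −11.0 kJ mol⁻¹)
    catalyst intermediate A → catalyst intermediate B (k = 1.90 min⁻¹, Ea = 82.0 kJ mol⁻¹)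
    reagent + catalyst intermediate B ⇌ catalyst intermediate C (K = 280 M⁻¹, k = 110 M⁻¹ min⁻¹, Ea = 39.0 kJ mol⁻¹, ΔH = −30.0 kJ mol⁻¹)
    (constants at 0 °C)

Saturday's holds 0.00474 M of self-condensation product at 25.0 min, more than the cover. Twice that product, less the spare, is 22.9% of the substrate charge, which puts the ceiling at 77.1%. Tuesday's 0.00554 M gives a ceiling of 64.7% the same way. The neighbouring flask is Saturday's with 0.0022 M of free catalyst. It holds 0.00405 M of product, so its ceiling is 87.7%, and it gives 87.2% of target.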